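We have no constants for D and E yet, so for your quick number we reckon from the readings alone, with every charge of E counted in equivalents of the D charge.

| flask | D | E | remark | time |
|---|---|---|---|---|
| amber | 0.020 M | 0.026 M | run made earlier |  |
| red | 0.020 M | 0.042 M | run made earlier |  |
| green | 0.020 M | 0.066 M | run made earlier |  |
| south-west | 0.020 M | 0.0300 M |  | 10 min |
| north-west | 0.020 M | 0.0500 M |  | 10 min |
| west | 0.020 M | 0.0600 M |  | 10 min |

- amber (time / min: Q / %, J / %): 1.33: 35.9, 7.7; 3.00: 39.3, 5.2; 4.00: 39.6, 4.6; 6.00: 39.1, 2.8; 8.00: 39.0, 1.9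
- red (time / min: Q / %, J / %): 0.667: 52.8, 6.2; 2.00: 69.6, 3.0; 3.00: 71.3, 1.9; 5.00: 73.5, 1.8; 8.00: 72.6, 1.6
- green (time / min: Q / %, J / %): 0.667: 76.3, 1.8; 2.00: 91.4, 0; 3.00: 94.5, 1.0; 5.00: 96.2, 0.5; 8.00: 96.7, 0

(each reading ± 0.5 percentage points)

- percent here means D units held: one X counts as two
- steps under discussion: E + J -> Q; D + E -> G; D + J -> X; E + G -> Q; E -> L; D + E -> J

- how much Q is there at the end, in percent of the D charged: for each flask in turn (south-west, north-west, west)

1. We take the last reading of each run, at 8.00 min, as the end, and compare the runs by the marginal return of E, meaning the fraction of the D charge gained as Q per added equivalent of E.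

2. Going from amber at 1.30 equivalents to red at 2.10, Q rises from 39.0% to 72.6%, so the return reads 0.420. A Q holds two E, so a return of 0.5 would put each added E into Q, and our reading is lower than that.

3. From red to green the return reads 0.201, which is lower than the first.

4. Applying these returns along straight lines, we get 47.4% for south-west, 80.6% for north-west and 90.7% for west.

5. Your forecast, read along “the curved, saturating yield against E”, says 48%, 85% and 93%, which is higher than ours in north-west and in west.

    E + J → Q (k = 5.33 L mol⁻¹ s⁻¹)
    D + E → G (k = 0.842 L mol⁻¹ s⁻¹)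
    D + J → X (k = 0.740 L mol⁻¹ s⁻¹)
    E + G → Q (k = 0.856 L mol⁻¹ s⁻¹)
    E → L (k = 0.00614 s⁻¹)
    D + E → J (k = 1.36 L mol⁻¹ s⁻¹)

The flasks give 48.1%, 86.0% and 94.0%, so the forecast holds within its margin, and the return comes to 0.455 from amber to south-west, against our 0.420, and 0.335 from red to north-west, against our 0.201. In north-west, with the other concentrations as charged, G has a half-life of 0.27 min by E + G → Q alone, shorter than the 1.9 min of E by E → L alone. Yet at 10.0 min north-west still holds G at 9.05% with E at 0.14% of its charge. A longer run makes no difference: at 100 min north-west holds Q at 86.1%.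

All runs were computed on assumed constants; noise was put on by code.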